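**Retrosynthetic overview**

1. The target is a 5-hydroxy-7-methoxy-2-(4-methoxyphenyl)chromone (flavone, unprimed locants, rings A, C, B) bonded through C3 to C6'' of a (2R)-5,7-dihydroxy-2-(4-hydroxyphenyl)chromanone (double-primed locants). Working backwards, the benzyl ethers go first, then the C2''–aryl bond (enantioselective conjugate addition of an arylboronic acid to a chromone), then that chromone ring (o-hydroxyacetophenone plus a one-carbon unit).
2. The strategy rests on the flavone C4 carbonyl being bonded to C4a of ring A, whose 5,7-dioxygenation is symmetric. Ring C is therefore opened at C4–C4a with O1–C2 kept, giving a (Z)-3-(3,5-dimethoxyphenoxy)-2,3-diarylacrylic acid that can close to one chromone only.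
3. That acid comes from an arylacetic ester by Claisen acylation with 4-methoxybenzoyl chloride, conversion of the enol to the vinyl chloride, addition–elimination by 3,5-dimethoxyphenoxide and saponification.
4. Repair of the protecting groups: the flavanone O1'' is the phloroglucinol oxygen para to the biaryl bond. That oxygen is carried as an allyl ether and the two ortho oxygens as benzyl ethers from the start, so the second pyranone ring can close only onto the para oxygen (6''-linked, not 8''-linked).
5. Ring order: flavone ring C (step 9), second chromone ring (step 13), C2'' stereocentre (step 14). Flavone O5 is freed by chelation-controlled demethylation (step 10) and the benzyl ethers fall last (step 15).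

Key step: step 9

Remark: the configuration of the C3–C6'' biaryl axis is not specified in the target and is treated as not fixed; from compound 16 onward the intermediates are drawn without an axial descriptor and may exist as rotamers that converge on the target.

**Route**

Step 1
Reactants: 1 3,5-bis(benzyloxy)phenol
Product: 3 2,6-bis(benzyloxy)-4-hydroxybenzaldehyde, via Vilsmeier iminium chloride 2 (not isolated)
Conditions: POCl3, DMF, MeCN, 0 °C → rt; then H2O, 40 °C
Reagents that add atoms: N,N-dimethylformamide, CN(C)C=O; water, O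
Why: Vilsmeier–Haack formylation, in which the free hydroxyl of a 3,5-dialkoxyphenol directs the chloroiminium ion mainly to the para carbon flanked by the two benzyloxy groups; the minor, chelated ortho aldehyde is less polar and should be removable by chromatography.

Step 2
Reactants: 3 2,6-bis(benzyloxy)-4-hydroxybenzaldehyde
Product: 4 4-(allyloxy)-2,6-bis(benzyloxy)benzaldehyde
Conditions: allyl bromide, K2CO3, DMF, rt
Reagents that add atoms: allyl bromide, C=CCBr
Why: Williamson etherification of the only free (and acidic, para-formyl) phenol, which marks the para oxygen with a group removable independently of benzyl and methyl ethers.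

Step 3
Reactants: 4 4-(allyloxy)-2,6-bis(benzyloxy)benzaldehyde
Product: 5 5-(allyloxy)-1,3-bis(benzyloxy)-2-[2-(methanesulfinyl)-2-(methylsulfanyl)ethenyl]benzene (alkene isomers, racemic at sulfur)
Conditions: CH3S(O)CH2SCH3, PhCH2NMe3OH (Triton B, 40% in MeOH), THF, reflux
Reagents that add atoms: methyl (methylsulfanyl)methyl sulfoxide, CS(=O)CSC
Why: Knoevenagel-type condensation of the sulfur-stabilised carbanion with the aldehyde, the first half of the Ogura–Tsuchihashi arylacetic ester synthesis, which avoids the very labile 2,4,6-trialkoxybenzyl halides.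

Step 4
Reactants: 5 ketene dithioacetal S-oxide
Product: 6 methyl 2-[4-(allyloxy)-2,6-bis(benzyloxy)phenyl]acetate
Conditions: dry HCl, MeOH, 0 → 40 °C
Reagents that add atoms: methanol, CO
Why: acid-induced Pummerer-type methanolysis of the ketene dithioacetal S-oxide (second half of the Ogura–Tsuchihashi sequence) gives the homologated methyl ester with loss of dimethyl disulfide, and aryl benzyl and allyl ethers tolerate methanolic HCl.

Step 5
Reactants: 6 methyl 2-[4-(allyloxy)-2,6-bis(benzyloxy)phenyl]acetate; 7 4-methoxybenzoyl chloride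
Product: 8 methyl 2-[4-(allyloxy)-2,6-bis(benzyloxy)phenyl]-3-(4-methoxyphenyl)-3-oxopropanoate (racemic, enolisable)
Conditions: LiN(SiMe3)2 (2.2 equiv), THF, −78 °C; then 7, −78 → 0 °C; then 1 M HCl
Reagents that add atoms: none
Why: crossed Claisen C-acylation of the lithium ester enolate by the aroyl chloride, with the second equivalent of base converting the more acidic beta-keto ester into its enolate and so stopping further acylation.

Step 6
Reactants: 8 beta-keto ester
Product: 9 methyl (Z)-2-[4-(allyloxy)-2,6-bis(benzyloxy)phenyl]-3-chloro-3-(4-methoxyphenyl)prop-2-enoate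
Conditions: PPh3Cl2, Et3N, MeCN, 0 → 60 °C
Reagents that add atoms: dichlorotriphenylphosphorane, ClP(Cl)(c1ccccc1)(c1ccccc1)c1ccccc1
Why: Appel-type deoxychlorination of the enol through its enoxyphosphonium salt, with chloride adding to the beta carbon and expelling Ph3PO; a phosphorus electrophile is used because POCl3/DMF would formylate the trialkoxyphenyl ring, and either alkene isomer is usable later.

Step 7
Reactants: 9 vinyl chloride; 10 3,5-dimethoxyphenol
Product: 11 methyl (Z)-2-[4-(allyloxy)-2,6-bis(benzyloxy)phenyl]-3-(3,5-dimethoxyphenoxy)-3-(4-methoxyphenyl)prop-2-enoate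
Conditions: Cs2CO3, DMF, 80 °C
Reagents that add atoms: none
Why: nucleophilic vinylic substitution (addition–elimination) of the caesium phenoxide at the beta carbon of the chloroacrylate, the ester stabilising the intermediate carbanion; an E/Z mixture is acceptable because both isomers converge in step 9.

Step 8
Reactants: 11 aryloxyacrylate methyl ester
Product: 12 (Z)-2-[4-(allyloxy)-2,6-bis(benzyloxy)phenyl]-3-(3,5-dimethoxyphenoxy)-3-(4-methoxyphenyl)prop-2-enoic acid
Conditions: LiOH·H2O, THF/MeOH/H2O, 60 °C; then 1 M HCl to pH 3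
Reagents that add atoms: lithium hydroxide, [Li+].[OH-]
Why: saponification of the methyl ester, as is routine for 3-aryloxyacrylates; the donor-substituted, fully substituted beta carbon is a poor acceptor for hydroxide, so the aryloxy group should stay in place.

Step 9
Reactants: 12 (Z)-aryloxyacrylic acid
Product: 14 3-[4-(allyloxy)-2,6-bis(benzyloxy)phenyl]-5,7-dimethoxy-2-(4-methoxyphenyl)-4H-chromen-4-one, via mixed trifluoroacetic anhydride 13 (not isolated)
Conditions: (CF3CO)2O (1.5 equiv), CH2Cl2, 0 °C → rt
Reagents that add atoms: none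
Why: The anhydride converts the acid into the acyl trifluoroacetate 13, whose acyl carbon (in equilibrium with the acylium ion) is attacked by the phenoxy carbon ortho to the ether oxygen, a carbon that is also ortho and para to the two methoxy groups; proton loss gives the aryl ketone, an intramolecular Friedel–Crafts acylation of the kind long used to turn 3-aryloxyacrylic acids into chromones, here on a tetrasubstituted alkene. Ring C closes in a 6-exo-trig sense at the acyl carbon, forming C4–C4a while O1–C2 is already in place. No stereocentre is created. Regiochemistry needs no control, because the 3,5-dimethoxyphenoxy ring has a mirror plane through its C–O axis and both ortho carbons give the same 5,7-dimethoxychromone. Indenone formation is disfavoured because the anisyl ortho carbon is meta to its methoxy group and that five-membered closure is open only to the E acid, while the trifluoroacetic acid released protonates the push–pull alkene at the alpha carbon and so feeds E into the cyclising Z isomer. Intermolecular trifluoroacetylation of the trialkoxyphenyl ring is held back by the small excess of anhydride at 0 °C, the ring closure being much faster.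

Step 10
Reactants: 14 5,7-dimethoxychromone
Product: 15 3-[4-(allyloxy)-2,6-bis(benzyloxy)phenyl]-5-hydroxy-7-methoxy-2-(4-methoxyphenyl)-4H-chromen-4-one
Conditions: MgI2·OEt2 (3 equiv), toluene/THF, 70 °C; then 1 M HCl
Reagents that add atoms: none
Why: chelation-controlled peri-demethylation, in which magnesium bound between the C4 carbonyl oxygen and O5 activates only that methyl group for SN2 attack by iodide, so the non-chelated methyl, benzyl and allyl ethers should remain.

Step 11
Reactants: 15 5-hydroxyflavone
Product: 16 3-[3-acetyl-4-(allyloxy)-2,6-bis(benzyloxy)phenyl]-5-hydroxy-7-methoxy-2-(4-methoxyphenyl)-4H-chromen-4-one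
Conditions: AcOH, (CF3CO)2O, H3PO4 (cat.), CH2Cl2, 0 °C → rt; then K2CO3, MeOH, rt
Reagents that add atoms: acetic acid, CC(=O)O
Why: Friedel–Crafts acetylation by acetyl trifluoroacetate formed in the flask, which reaches only the phloroglucinol triether ring (its two free carbons are equivalent, while ring A is deactivated by the pyranone carbonyl) and needs no Lewis acid that would cleave the ethers; the methanolic carbonate wash removes any ester formed at O5.

Step 12
Reactants: 16 allyl ether
Product: 17 3-[3-acetyl-2,6-bis(benzyloxy)-4-hydroxyphenyl]-5-hydroxy-7-methoxy-2-(4-methoxyphenyl)-4H-chromen-4-one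
Conditions: Pd(PPh3)4 (5 mol%), morpholine, THF, rt
Reagents that add atoms: none
Why: Tsuji–Trost deallylation, in which zerovalent palladium ionises the allyl aryl ether to a pi-allyl complex that morpholine captures, freeing only the para phenol next to the acetyl group.

Step 13
Reactants: 17 o-hydroxyacetophenone
Product: 19 5,7-bis(benzyloxy)-6-[5-hydroxy-7-methoxy-2-(4-methoxyphenyl)-4-oxo-4H-chromen-3-yl]-4H-chromen-4-one, via enaminone 18 (not isolated)
Conditions: Me2NCH(OMe)2, toluene, 95 °C; then conc. HCl, CH2Cl2, 40 °C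
Reagents that add atoms: N,N-dimethylformamide dimethyl acetal, COC(OC)N(C)C
Why: enaminone formation at the acetyl methyl group followed by acid-induced addition of the adjacent phenol and loss of dimethylamine (standard chromone synthesis); the only hydroxyl next to the ketone is the para oxygen, which fixes the 6''-linked ring fusion.

Step 14
Reactants: 19 chromone; 20 4-(benzyloxy)phenylboronic acid
Product: 21 (2R)-5,7-bis(benzyloxy)-2-[4-(benzyloxy)phenyl]-6-[5-hydroxy-7-methoxy-2-(4-methoxyphenyl)-4-oxo-4H-chromen-3-yl]-2,3-dihydro-4H-chromen-4-one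
Conditions: Pd(OCOCF3)2 (5 mol%), (S)-4-tert-butyl-2-(pyridin-2-yl)-4,5-dihydrooxazole (6 mol%), NH4PF6 (30 mol%), H2O (5 equiv), ClCH2CH2Cl, 60 °C
Reagents that add atoms: none
Why: enantioselective conjugate addition of an arylboronic acid to a chromone under divalent palladium/pyridine-oxazoline catalysis (Hayashi–Miyaura-type 1,4-addition), in which the aryl–palladium species can insert only the disubstituted C2''=C3'' bond (flavone C2=C3 is fully substituted), the tert-butyl group of the (S)-ligand shields one enone face so that aryl is delivered to the face of C2'' giving 2''R, as expected from the behaviour of this ligand with chromone itself, and water protonates the enolate before the ring can open.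

Step 15
Reactants: 21 tris(benzyl) ether
Product: 22 (2R)-5,7-dihydroxy-2-(4-hydroxyphenyl)-6-[5-hydroxy-7-methoxy-2-(4-methoxyphenyl)-4-oxo-4H-chromen-3-yl]-2,3-dihydro-4H-chromen-4-one
Conditions: H2 (1 atm), Pd/C (10 wt%), EtOAc/MeOH, rt
Reagents that add atoms: none
Why: hydrogenolysis of the three aryl benzyl ethers under neutral conditions, which avoids the base-induced retro-oxa-Michael opening that would racemise C2''; the tetrasubstituted flavone C2=C3 bond and the hydrogen-bonded aryl ketones should not be reduced at 1 atm.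

**Compound list**

1 | 3,5-bis(benzyloxy)phenol | Oc1cc(OCc2ccccc2)cc(OCc2ccccc2)c1 | starting material
2 | [2,6-bis(benzyloxy)-4-hydroxyphenyl]methylidene-dimethyliminium chloride | C[N+](C)=Cc1c(OCc2ccccc2)cc(O)cc1OCc1ccccc1.[Cl-] | intermediate
3 | 2,6-bis(benzyloxy)-4-hydroxybenzaldehyde | O=Cc1c(OCc2ccccc2)cc(O)cc1OCc1ccccc1 | intermediate
4 | 4-(allyloxy)-2,6-bis(benzyloxy)benzaldehyde | O=Cc1c(OCc2ccccc2)cc(OCC=C)cc1OCc1ccccc1 | intermediate
5 | 5-(allyloxy)-1,3-bis(benzyloxy)-2-[2-(methanesulfinyl)-2-(methylsulfanyl)ethenyl]benzene (alkene isomers, racemic at sulfur) | CSC(=Cc1c(OCc2ccccc2)cc(OCC=C)cc1OCc1ccccc1)S(C)=O | intermediate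
6 | methyl 2-[4-(allyloxy)-2,6-bis(benzyloxy)phenyl]acetate | COC(=O)Cc1c(OCc2ccccc2)cc(OCC=C)cc1OCc1ccccc1 | intermediate
7 | 4-methoxybenzoyl chloride | COc1ccc(C(Cl)=O)cc1 | starting material
8 | methyl 2-[4-(allyloxy)-2,6-bis(benzyloxy)phenyl]-3-(4-methoxyphenyl)-3-oxopropanoate (racemic) | COC(=O)C(C(=O)c1ccc(OC)cc1)c1c(OCc2ccccc2)cc(OCC=C)cc1OCc1ccccc1 | intermediate
9 | methyl (Z)-2-[4-(allyloxy)-2,6-bis(benzyloxy)phenyl]-3-chloro-3-(4-methoxyphenyl)prop-2-enoate | COC(=O)/C(c1c(OCc2ccccc2)cc(OCC=C)cc1OCc1ccccc1)=C(\Cl)c1ccc(OC)cc1 | intermediate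
10 | 3,5-dimethoxyphenol | COc1cc(O)cc(OC)c1 | starting material
11 | methyl (Z)-2-[4-(allyloxy)-2,6-bis(benzyloxy)phenyl]-3-(3,5-dimethoxyphenoxy)-3-(4-methoxyphenyl)prop-2-enoate | COC(=O)/C(c1c(OCc2ccccc2)cc(OCC=C)cc1OCc1ccccc1)=C(\Oc1cc(OC)cc(OC)c1)c1ccc(OC)cc1 | intermediate
12 | (Z)-2-[4-(allyloxy)-2,6-bis(benzyloxy)phenyl]-3-(3,5-dimethoxyphenoxy)-3-(4-methoxyphenyl)prop-2-enoic acid | OC(=O)/C(c1c(OCc2ccccc2)cc(OCC=C)cc1OCc1ccccc1)=C(\Oc1cc(OC)cc(OC)c1)c1ccc(OC)cc1 | intermediate
13 | (Z)-2-[4-(allyloxy)-2,6-bis(benzyloxy)phenyl]-3-(3,5-dimethoxyphenoxy)-3-(4-methoxyphenyl)prop-2-enoic trifluoroacetic anhydride | O=C(OC(=O)C(F)(F)F)/C(c1c(OCc2ccccc2)cc(OCC=C)cc1OCc1ccccc1)=C(\Oc1cc(OC)cc(OC)c1)c1ccc(OC)cc1 | intermediate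
14 | 3-[4-(allyloxy)-2,6-bis(benzyloxy)phenyl]-5,7-dimethoxy-2-(4-methoxyphenyl)-4H-chromen-4-one | COc1ccc(-c2oc3cc(OC)cc(OC)c3c(=O)c2-c2c(OCc3ccccc3)cc(OCC=C)cc2OCc2ccccc2)cc1 | intermediate
15 | 3-[4-(allyloxy)-2,6-bis(benzyloxy)phenyl]-5-hydroxy-7-methoxy-2-(4-methoxyphenyl)-4H-chromen-4-one | COc1ccc(-c2oc3cc(OC)cc(O)c3c(=O)c2-c2c(OCc3ccccc3)cc(OCC=C)cc2OCc2ccccc2)cc1 | intermediate
16 | 3-[3-acetyl-4-(allyloxy)-2,6-bis(benzyloxy)phenyl]-5-hydroxy-7-methoxy-2-(4-methoxyphenyl)-4H-chromen-4-one | COc1ccc(-c2oc3cc(OC)cc(O)c3c(=O)c2-c2c(OCc3ccccc3)cc(OCC=C)c(C(C)=O)c2OCc2ccccc2)cc1 | intermediate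
17 | 3-[3-acetyl-2,6-bis(benzyloxy)-4-hydroxyphenyl]-5-hydroxy-7-methoxy-2-(4-methoxyphenyl)-4H-chromen-4-one | COc1ccc(-c2oc3cc(OC)cc(O)c3c(=O)c2-c2c(OCc3ccccc3)cc(O)c(C(C)=O)c2OCc2ccccc2)cc1 | intermediate
18 | (E)-1-{2,4-bis(benzyloxy)-6-hydroxy-3-[5-hydroxy-7-methoxy-2-(4-methoxyphenyl)-4-oxo-4H-chromen-3-yl]phenyl}-3-(dimethylamino)prop-2-en-1-one | COc1ccc(-c2oc3cc(OC)cc(O)c3c(=O)c2-c2c(OCc3ccccc3)cc(O)c(C(=O)/C=C/N(C)C)c2OCc2ccccc2)cc1 | intermediate
19 | 5,7-bis(benzyloxy)-6-[5-hydroxy-7-methoxy-2-(4-methoxyphenyl)-4-oxo-4H-chromen-3-yl]-4H-chromen-4-one | COc1ccc(-c2oc3cc(OC)cc(O)c3c(=O)c2-c2c(OCc3ccccc3)cc3occc(=O)c3c2OCc2ccccc2)cc1 | intermediate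
20 | 4-(benzyloxy)phenylboronic acid | OB(O)c1ccc(OCc2ccccc2)cc1 | starting material
21 | (2R)-5,7-bis(benzyloxy)-2-[4-(benzyloxy)phenyl]-6-[5-hydroxy-7-methoxy-2-(4-methoxyphenyl)-4-oxo-4H-chromen-3-yl]-2,3-dihydro-4H-chromen-4-one | COc1ccc(-c2oc3cc(OC)cc(O)c3c(=O)c2-c2c(OCc3ccccc3)cc3c(c2OCc2ccccc2)C(=O)C[C@H](c2ccc(OCc4ccccc4)cc2)O3)cc1 | intermediate
22 | (2R)-5,7-dihydroxy-2-(4-hydroxyphenyl)-6-[5-hydroxy-7-methoxy-2-(4-methoxyphenyl)-4-oxo-4H-chromen-3-yl]-2,3-dihydro-4H-chromen-4-one | COc1ccc(-c2oc3cc(OC)cc(O)c3c(=O)c2-c2c(O)cc3c(c2O)C(=O)C[C@H](c2ccc(O)cc2)O3)cc1 | target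

**Step count and risks**

Total step count: 15. Longest linear sequence: 15 steps (1 to 22).

Steps most likely to fail:

Step 9, the key cyclisation. The activated acyl group may be captured by an ortho benzyloxy oxygen of the neighbouring aryl ring (lactonisation with loss of a benzyl group). The electron-rich rings may also be trifluoroacetylated from outside before the ring closes, or E-to-Z equilibration may lag behind these processes. The fallback replaces the electrophilic closure by an anionic one and sets out from 9 and 10. Phenol 10 would be brominated with N-bromosuccinimide in CH2Cl2 at −78 °C to 2-bromo-3,5-dimethoxyphenol F1, separated from its 4-bromo isomer. F1 would displace the chloride of 9 (Cs2CO3, DMF, 80 °C) to give methyl (Z)-2-[4-(allyloxy)-2,6-bis(benzyloxy)phenyl]-3-(2-bromo-3,5-dimethoxyphenoxy)-3-(4-methoxyphenyl)prop-2-enoate F2. Bromine–lithium exchange with n-BuLi in THF at −100 to −78 °C would place the carbanion on the carbon ortho to the ether oxygen, which attacks the cis ester (Parham cycloacylation) and closes C4–C4a without any acylium species. The E isomer of F2 would be returned to the equilibrium by warming with caesium phenoxide. The fallback rejoins the route at 14.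

Step 14, the enantioselective conjugate addition. Insertion into a 5-alkoxy-6-aryl chromone may be slow, the chelating 5-hydroxy-4-oxo unit of the flavone may bind the catalyst, protodeboronation may outrun addition, and reversible opening of the enolate to a chalcone would erode the enantiomeric purity. The fallback sets out from 17 and uses a condensation–cyclisation–resolution sequence. Claisen–Schmidt condensation with 4-(benzyloxy)benzaldehyde (KOH, EtOH, rt) would give (E)-1-{2,4-bis(benzyloxy)-6-hydroxy-3-[5-hydroxy-7-methoxy-2-(4-methoxyphenyl)-4-oxo-4H-chromen-3-yl]phenyl}-3-[4-(benzyloxy)phenyl]prop-2-en-1-one F3. Oxa-Michael closure (NaOAc, EtOH, reflux) through the only free ortho hydroxyl would give racemic 5,7-bis(benzyloxy)-2-[4-(benzyloxy)phenyl]-6-[5-hydroxy-7-methoxy-2-(4-methoxyphenyl)-4-oxo-4H-chromen-3-yl]-2,3-dihydro-4H-chromen-4-one F4. Preparative HPLC on an amylose tris(3,5-dimethylphenylcarbamate) phase would then deliver the 2R enantiomer, which is 21, where the fallback rejoins the route.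

Step 7, the vinylic substitution. The ortho benzyloxy groups of the twisted aryl ring sit above and below the alkene and may block the approach of the phenoxide to the beta carbon; attack through a ring carbon of the ambident phenoxide or at the ester carbonyl may then take over. The fallback sets out from 8 and forms the C–O bond by in-plane metal-catalysed coupling instead. Compound 8 would be converted with PPh3Br2 and Et3N in MeCN into methyl (Z)-2-[4-(allyloxy)-2,6-bis(benzyloxy)phenyl]-3-bromo-3-(4-methoxyphenyl)prop-2-enoate F5. F5 would be coupled with 10 under Ullmann-type vinyl etherification (CuI 10 mol%, N,N-dimethylglycine, Cs2CO3, dioxane, 90 °C), a copper catalyst being chosen because zerovalent palladium would ionise the allyl ether. The fallback rejoins the route at 11.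

**Further compounds**

F1 | step 9 | 2-bromo-3,5-dimethoxyphenol | COc1cc(O)c(Br)c(OC)c1
F2 | step 9 | methyl (Z)-2-[4-(allyloxy)-2,6-bis(benzyloxy)phenyl]-3-(2-bromo-3,5-dimethoxyphenoxy)-3-(4-methoxyphenyl)prop-2-enoate | COC(=O)/C(c1c(OCc2ccccc2)cc(OCC=C)cc1OCc1ccccc1)=C(\Oc1cc(OC)cc(OC)c1Br)c1ccc(OC)cc1
F3 | step 14 | (E)-1-{2,4-bis(benzyloxy)-6-hydroxy-3-[5-hydroxy-7-methoxy-2-(4-methoxyphenyl)-4-oxo-4H-chromen-3-yl]phenyl}-3-[4-(benzyloxy)phenyl]prop-2-en-1-one | COc1ccc(-c2oc3cc(OC)cc(O)c3c(=O)c2-c2c(OCc3ccccc3)cc(O)c(C(=O)/C=C/c3ccc(OCc4ccccc4)cc3)c2OCc2ccccc2)cc1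
F4 | step 14 | racemic 5,7-bis(benzyloxy)-2-[4-(benzyloxy)phenyl]-6-[5-hydroxy-7-methoxy-2-(4-methoxyphenyl)-4-oxo-4H-chromen-3-yl]-2,3-dihydro-4H-chromen-4-one | COc1ccc(-c2oc3cc(OC)cc(O)c3c(=O)c2-c2c(OCc3ccccc3)cc3c(c2OCc2ccccc2)C(=O)CC(c2ccc(OCc4ccccc4)cc2)O3)cc1
F5 | step 7 | methyl (Z)-2-[4-(allyloxy)-2,6-bis(benzyloxy)phenyl]-3-bromo-3-(4-methoxyphenyl)prop-2-enoate | COC(=O)/C(c1c(OCc2ccccc2)cc(OCC=C)cc1OCc1ccccc1)=C(\Br)c1ccc(OC)cc1
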